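**Plan**
- Locants follow a eudesmane-style count. C3 is the O-bearing quaternary carbon, C5 the fusion methine, C7 the side-chain methine and C10 the methyl-bearing fusion carbon. C1–C5 plus C10 form ring A and C5–C10 form ring B. Ring C is the ether arene and ring D is the free phenol.
- Cuts, in order: the allyl–aryl bond on ring C, the C–D biaryl bond, then C3–C4 of ring A. The C3–O bond is not cut; it is traced back to the acyl–oxygen bond of an aryl ester.
- Enabling feature: C3 carries only CH3, OAr and the ring methylenes C2 and C4, and lies 1,3 to C5. It therefore maps onto the carbonyl carbon of an aryl 3-(cyclohexyl)propanoate, once that carbon has been methylenated (giving the CH3) and bonded to an exocyclic methylene carbon (C4) on ring B.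
- Forward order: ring B comes from (R)-carvone, and the C1–C3 chain is added at C10 by Michael addition. The phenol is then acylated, both carbonyls are methylenated, ring A is closed cationically and C5=C6 is reduced. Ring D and the ring C allyl group are coupled on last, followed by desilylation.
- Stereochemistry: C7 comes from (R)-carvone, C10 from the (R)-1-phenylethylamine imine, C3 from the chair transition state of the ring closure, and C5 from radical (HAT) hydrogenation to the trans-decalin.

Key step: step 8

Assumption: the SMILES descriptors are read as (2R,4aS,7R,8aS), that is a trans-decalin with 10β-methyl, 5α-H, equatorial 7β-(2-hydroxypropan-2-yl), axial 3α-aryloxy and equatorial 3β-methyl; the decalin locants are also used for the monocyclic precursors.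

**Route**

Step 1
Reactants: 1 (R)-carvone
Product: 2 (2R,5R)-2-methyl-5-(prop-1-en-2-yl)cyclohexan-1-one (trans-dihydrocarvone; its C10 epimer accompanies it)
Conditions: Zn, KOH, EtOH/H2O, reflux
Reagents that add atoms: none
Why: Dissolving-metal conjugate reduction of the enone leaves the isolated isopropenyl group and C7 untouched, and the epimer mixture at C10 does not matter because that centre is flattened in step 2.

Step 2
Reactants: 2 dihydrocarvone; 3 (R)-1-phenylethylamine; 4 methyl acrylate
Product: 7 methyl 3-[(1S,4R)-1-methyl-2-oxo-4-(prop-1-en-2-yl)cyclohexyl]propanoate, via ketimine 5 (not isolated), via Michael adduct ketimine 6 (not isolated)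
Conditions: 3, TsOH (cat.), PhMe, reflux, Dean–Stark; 4, THF, 45 °C; 20% aq AcOH, rt
Reagents that add atoms: methyl acrylate (4), C=CC(=O)OC; water, O
Why: In this chiral-imine Michael addition the more substituted secondary-enamine tautomer reacts in a compact aza-ene-like transition state on the face away from the phenyl group, so the (R)-amine sets C10 as S (chain trans to the C7 group) against the ring's own axial-attack bias, as this imine is known to do with vinyl ketones; a plain methyl ester is chosen because the adduct of an activated aryl acrylate would acylate the enamine nitrogen and end as a lactam.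

Step 3
Reactants: 7 keto ester
Product: 8 methyl 3-[(1S,4R)-4-(2-hydroxypropan-2-yl)-1-methyl-2-oxocyclohexyl]propanoate
Conditions: Co(acac)2 (cat.), PhSiH3, O2 (1 atm), THF, rt
Reagents that add atoms: dioxygen, O=O
Why: In the Mukaiyama hydration, hydrogen-atom transfer to the only alkene followed by O2 capture and reduction gives the Markovnikov tertiary alcohol without touching ketone, ester or either stereocentre.

Step 4
Reactants: 8 hydroxy keto ester
Product: 9 3-[(1S,4R)-4-(2-hydroxypropan-2-yl)-1-methyl-2-oxocyclohexyl]propanoic acid
Conditions: LiOH, THF/MeOH/H2O, rt; 1 M HCl to pH 3–4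
Reagents that add atoms: lithium hydroxide, [Li+].[OH-]
Why: This is a standard saponification of an unhindered methyl ester in which nothing can epimerise, since C10 is quaternary and C7 is not acidic.

Step 5
Reactants: 9 hydroxy keto acid; 10 2-bromo-4-chlorophenol
Product: 11 2-bromo-4-chlorophenyl 3-[(1S,4R)-4-(2-hydroxypropan-2-yl)-1-methyl-2-oxocyclohexyl]propanoate
Conditions: 10, EDC·HCl, DMAP, CH2Cl2, 0 °C → rt
Reagents that add atoms: 2-bromo-4-chlorophenol (10), Oc1ccc(Cl)cc1Br
Why: In the Steglich esterification the acylpyridinium ion is taken up by the acidic phenol while the hindered tertiary alcohol stays free, so the future ether C–O bond is made as an easy acyl–oxygen bond.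

Step 6
Reactants: 11 aryl ester
Product: 12 2-bromo-4-chlorophenyl 3-[(1S,4R)-1-methyl-2-oxo-4-(2-triethylsilyloxypropan-2-yl)cyclohexyl]propanoate
Conditions: TESOTf, 2,6-lutidine, CH2Cl2, −78 → 0 °C
Reagents that add atoms: triethylsilyl triflate, CC[Si](CC)(CC)OS(=O)(=O)C(F)(F)F
Why: A silyl triflate with a hindered pyridine base silylates tertiary alcohols at low temperature faster than it enolises a ketone, and the TES ether keeps O11 from consuming the titanium reagent and from trapping the cations of step 8.

Step 7
Reactants: 12 TES-protected keto aryl ester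
Product: 14 2-bromo-4-chloro-1-({4-[(1S,4R)-1-methyl-2-methylidene-4-(2-triethylsilyloxypropan-2-yl)cyclohexyl]but-1-en-2-yl}oxy)benzene, via methylene aryl ester 13 (not isolated)
Conditions: Cp2TiMe2 (5 equiv), PhMe, 75 °C, dark; filtration through basic Al2O3
Reagents that add atoms: dimethyltitanocene Cp2TiMe2, C[Ti](C)(C1C=CC=C1)C1C=CC=C1
Why: In the Petasis methylenation, thermally generated Cp2Ti=CH2 converts carbonyl groups by [2+2] cycloaddition and cycloreversion; it works on hindered enolisable ketones and on aryl esters (which give aryl enol ethers), is neither acidic nor basic, and leaves aryl halides and silyl ethers alone.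

Step 8
Reactants: 14 aryl enol ether tethered to the ring B methylenecyclohexane
Product: 17 (3R,7R,10S)-3α-(2-bromo-4-chlorophenoxy)-3β,10β-dimethyl-7β-(2-triethylsilyloxypropan-2-yl)-Δ5(6)-octalin, via aryloxycarbenium ion 15 (not isolated), via tertiary C5 cation 16 (not isolated)
Conditions: Tf2NH (5 mol %), anhydrous CH2Cl2 (0.01 M), −78 → −40 °C; Et3N quench
Reagents that add atoms: none
Why: Tf2NH protonates the terminal CH2 of the aryl enol ether, the most basic π bond in 14, to give aryloxycarbenium ion 15, whose carbon C3 is attacked by the terminal carbon C4 of the ring B methylene group; the tertiary cation 16 then gives up its axial H6 to the next molecule of 14, so the reaction is an acid-catalysed isomerisation run as a proton chain. The reaction type is the Prins-type oxocarbenium–alkene cyclisation known for alkyl enol ethers and ketals tethered to 1,1-disubstituted alkenes, and the aryl group only makes the cation less stabilised and therefore more electrophilic. Ring A closes 6-endo-trig with respect to C4=C5 (both alkene carbons end up in the ring) and exo with respect to the C3=O+ bond, through a chair. The new centre C3 (R) is controlled by ring B, which its equatorial C7 group locks with the C10 methyl axial and the tether equatorial: C3 can reach only the α face of C4, and in that chair the C3 methyl takes the equatorial site and the smaller aryloxy group the axial α site, where its oxygen also faces the charge building up at C5. The step needs protonation of the enol ether before the alkene, survival of the tertiary ether and no capture of C5 by oxygen or arene; these are secured by a catalytic amount of acid at low temperature and high dilution, by the bromine and chlorine atoms (weakly basic ether oxygen, arene too electron-poor for Friedel–Crafts closure) and by the TES group on O11. Loss of H4 instead of H6 would give the C4=C5 isomer, which step 9 should turn into the same 18.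

Step 9
Reactants: 17 octalin aryl ether
Product: 18 (3R,5S,7R,10S)-3α-(2-bromo-4-chlorophenoxy)-3β,10β-dimethyl-7β-(2-triethylsilyloxypropan-2-yl)-trans-decalin (5α-H)
Conditions: Mn(dpm)3 (cat.), PhSiH3, t-BuOOH, i-PrOH, rt
Reagents that add atoms: none
Why: Mn-catalysed HAT hydrogenation delivers hydrogen atoms one at a time, first to C6 and then to the tertiary centre C5, which takes its hydrogen axially on the α face opposite the C10 methyl to give the more stable trans-decalin, and these radical conditions spare aryl bromide, aryl chloride, tertiary ether and silyl ether.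

Step 10
Reactants: 19 4-bromophenol; 20 allyl bromide
Product: 21 1-(allyloxy)-4-bromobenzene
Conditions: K2CO3, acetone, reflux
Reagents that add atoms: allyl bromide (20), C=CCBr
Why: This is a Williamson ether synthesis between a phenoxide and a reactive allylic bromide.

Step 11
Reactants: 21 allyl 4-bromophenyl ether
Product: 22 2-allyl-4-bromophenol
Conditions: N,N-diethylaniline, 200 °C
Reagents that add atoms: none
Why: The aromatic Claisen rearrangement, a [3,3]-sigmatropic shift to a free ortho position followed by tautomerisation, places the allyl group ortho to oxygen and meta to bromine.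

Step 12
Reactants: 22 2-allyl-4-bromophenol
Product: 23 (2-allyl-4-bromophenoxy)triisopropylsilane
Conditions: TIPSCl, imidazole, DMF, rt
Reagents that add atoms: triisopropylsilyl chloride, CC(C)[Si](Cl)(C(C)C)C(C)C
Why: Imidazole-promoted silylation installs a bulky aryl silyl ether that withstands the aqueous base of both cross-couplings and still leaves with fluoride.

Step 13
Reactants: 23 aryl bromide
Product: 24 [2-allyl-4-(4,4,5,5-tetramethyl-1,3,2-dioxaborolan-2-yl)phenoxy]triisopropylsilane (ring D boronate)
Conditions: B2pin2, Pd(dppf)Cl2 (cat.), KOAc, 1,4-dioxane, 80 °C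
Reagents that add atoms: bis(pinacolato)diboron, CC1(C)OB(OC1(C)C)B1OC(C)(C)C(C)(C)O1
Why: Miyaura borylation of the aryl bromide uses only the weak base acetate, conditions under which allyl arenes and silyl ethers persist.

Step 14
Reactants: 18 bromo chloro aryl ether; 24 ring D boronate
Product: 25 biaryl chloride (ring D joined ortho to the ether oxygen of ring C; Cl para to that oxygen; TES and TIPS retained)
Conditions: Pd(dppf)Cl2 (cat.), K3PO4, 1,4-dioxane/H2O, 80 °C
Reagents that add atoms: boronate 24, C=CCc1cc(B2OC(C)(C)C(C)(C)O2)ccc1O[Si](C(C)C)(C(C)C)C(C)C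
Why: The Suzuki–Miyaura coupling is chemoselective because oxidative addition with a bisphosphine palladium catalyst is much faster at C–Br than at the C–Cl bond of the electron-rich ring.

Step 15
Reactants: 25 biaryl chloride; 26 allylboronic acid pinacol ester
Product: 27 bis-silyl ether of the target (ring C allyl group in place)
Conditions: 26, Pd(OAc)2 (cat.), SPhos, K3PO4, THF/H2O, 60 °C
Reagents that add atoms: allylB(pin) (26), C=CCB1OC(C)(C)C(C)(C)O1
Why: In this Suzuki–Miyaura allylation the electron-rich biaryl phosphine enables oxidative addition into the aryl chloride, and the unsubstituted allyl boronate raises no regiochemical question.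

Step 16
Reactants: 27 bis-silyl ether
Product: 29 target 2-[(2R,4aS,7R,8aS)-7-{[3',5-diallyl-4'-hydroxy-(1,1'-biphenyl)-2-yl]oxy}-4a,7-dimethyldecahydronaphthalen-2-yl]propan-2-ol, via C11 TES ether phenol 28 (not isolated)
Conditions: n-Bu4NF, THF, rt → 40 °C
Reagents that add atoms: none
Why: Fluoride cleaves both Si–O bonds (the aryl TIPS ether at once, the tertiary TES ether more slowly) under basic conditions that cannot ionise the tertiary aryl ether or move the allyl double bonds.

**Compound list**
1 | (R)-carvone | CC1=CC[C@H](CC1=O)C(C)=C | starting material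
2 | (2R,5R)-dihydrocarvone (with its C10 epimer) | C[C@@H]1CC[C@H](CC1=O)C(C)=C | intermediate
3 | (R)-1-phenylethylamine | C[C@@H](N)c1ccccc1 | starting material
4 | methyl acrylate | C=CC(=O)OC | starting material
5 | N-[(R)-1-phenylethyl] ketimine of 2 (C10 mobile through the enamine) | CC1CC[C@H](CC1=N[C@H](C)c1ccccc1)C(C)=C | intermediate
6 | Michael adduct ketimine | COC(=O)CC[C@]1(C)CC[C@@H](C(C)=C)CC1=N[C@H](C)c1ccccc1 | intermediate
7 | methyl 3-[(1S,4R)-1-methyl-2-oxo-4-(prop-1-en-2-yl)cyclohexyl]propanoate | COC(=O)CC[C@]1(C)CC[C@@H](C(C)=C)CC1=O | intermediate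
8 | methyl 3-[(1S,4R)-4-(2-hydroxypropan-2-yl)-1-methyl-2-oxocyclohexyl]propanoate | COC(=O)CC[C@]1(C)CC[C@@H](C(C)(C)O)CC1=O | intermediate
9 | 3-[(1S,4R)-4-(2-hydroxypropan-2-yl)-1-methyl-2-oxocyclohexyl]propanoic acid | OC(=O)CC[C@]1(C)CC[C@@H](C(C)(C)O)CC1=O | intermediate
10 | 2-bromo-4-chlorophenol | Oc1ccc(Cl)cc1Br | starting material
11 | 2-bromo-4-chlorophenyl ester of 9 | O=C(CC[C@]1(C)CC[C@@H](C(C)(C)O)CC1=O)Oc1ccc(Cl)cc1Br | intermediate
12 | TES ether of 11 | O=C(CC[C@]1(C)CC[C@@H](C(C)(C)O[Si](CC)(CC)CC)CC1=O)Oc1ccc(Cl)cc1Br | intermediate
13 | methylene aryl ester (ketone methylenated, ester intact) | O=C(CC[C@]1(C)CC[C@@H](C(C)(C)O[Si](CC)(CC)CC)CC1=C)Oc1ccc(Cl)cc1Br | intermediate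
14 | aryl enol ether tethered to the ring B methylenecyclohexane (key-step precursor) | C=C(Oc1ccc(Cl)cc1Br)CC[C@]1(C)CC[C@@H](C(C)(C)O[Si](CC)(CC)CC)CC1=C | intermediate
15 | aryloxycarbenium ion at C3 | CC(=[O+]c1ccc(Cl)cc1Br)CC[C@]1(C)CC[C@@H](C(C)(C)O[Si](CC)(CC)CC)CC1=C | intermediate
16 | tertiary C5 cation | Clc1ccc(O[C@]2(C)CC[C@]3(C)CC[C@@H](C(C)(C)O[Si](CC)(CC)CC)C[C+]3C2)c(Br)c1 | intermediate
17 | 3α-aryloxy-3β,10β-dimethyl-Δ5(6)-octalin (key-step product) | Clc1ccc(O[C@]2(C)CC[C@]3(C)CC[C@@H](C(C)(C)O[Si](CC)(CC)CC)C=C3C2)c(Br)c1 | intermediate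
18 | trans-decalin bromo chloro aryl ether (5α-H) | Clc1ccc(O[C@]2(C)CC[C@]3(C)CC[C@@H](C(C)(C)O[Si](CC)(CC)CC)C[C@H]3C2)c(Br)c1 | intermediate
19 | 4-bromophenol | Oc1ccc(Br)cc1 | starting material
20 | allyl bromide | C=CCBr | starting material
21 | 1-(allyloxy)-4-bromobenzene | C=CCOc1ccc(Br)cc1 | intermediate
22 | 2-allyl-4-bromophenol | C=CCc1cc(Br)ccc1O | intermediate
23 | (2-allyl-4-bromophenoxy)triisopropylsilane | C=CCc1cc(Br)ccc1O[Si](C(C)C)(C(C)C)C(C)C | intermediate
24 | ring D pinacol boronate | C=CCc1cc(B2OC(C)(C)C(C)(C)O2)ccc1O[Si](C(C)C)(C(C)C)C(C)C | intermediate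
25 | biaryl chloride | Clc1ccc(O[C@]2(C)CC[C@]3(C)CC[C@@H](C(C)(C)O[Si](CC)(CC)CC)C[C@H]3C2)c(-c2ccc(O[Si](C(C)C)(C(C)C)C(C)C)c(CC=C)c2)c1 | intermediate
26 | allylboronic acid pinacol ester | C=CCB1OC(C)(C)C(C)(C)O1 | starting material
27 | bis-silyl ether of the target | C=CCc1ccc(O[C@]2(C)CC[C@]3(C)CC[C@@H](C(C)(C)O[Si](CC)(CC)CC)C[C@H]3C2)c(-c2ccc(O[Si](C(C)C)(C(C)C)C(C)C)c(CC=C)c2)c1 | intermediate
28 | C11 TES ether of the target (free phenol) | C=CCc1ccc(O[C@]2(C)CC[C@]3(C)CC[C@@H](C(C)(C)O[Si](CC)(CC)CC)C[C@H]3C2)c(-c2ccc(O)c(CC=C)c2)c1 | intermediate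
29 | CNP0342687.1 | C=CCc1ccc(O[C@]2(C)CC[C@]3(C)CC[C@@H](C(C)(C)O)C[C@H]3C2)c(-c2ccc(O)c(CC=C)c2)c1 | target

**Step count**
- Total steps: 16.
- Longest linear sequence: 12 steps (steps 1–9 and 14–16) from (R)-carvone.
- The ring D branch (steps 10–13) has 4 steps.

**Steps most likely to fail**

1. Step 8 (ring closure). Four processes could defeat it:
   - loss of the phenol by adventitious hydrolysis of the enol ether;
   - loss of the phenol by ionisation of the newly formed tertiary ether;
   - proton shuffling to the internal enol ether without C–C bond formation;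
   - low facial selectivity at C3.

   The fallback separates C–C from C–O bond formation while closing the same C3–C4 bond. It sets out from 14 and comes back at 17. Brief treatment of 14 with oxalic acid in wet THF hydrolyses the enol ether to 4-[(1S,4R)-1-methyl-2-methylidene-4-(2-triethylsilyloxypropan-2-yl)cyclohexyl]butan-2-one F1. MeAlCl2 in CH2Cl2 at −78 → 0 °C then promotes the intramolecular carbonyl-ene (Prins) cyclisation of the ketone onto the same exocyclic methylene group. This should give the 3α-hydroxy-3β-methyl-Δ5(6)-octalin F2, and any C3 epimer can be removed at this alcohol stage. The sodium alkoxide of the alcohol (NaH, toluene, rt) is arylated without a metal catalyst by (2-bromo-4-chlorophenyl)(2,4,6-trimethoxyphenyl)iodonium tosylate F3, a method established for congested tertiary alkyl aryl ethers. The salt is made in one pot from commercial 2-bromo-4-chloro-1-iodobenzene, mCPBA, TsOH and 1,3,5-trimethoxybenzene.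

2. Step 7 (double methylenation). Three processes are of concern:
   - collapse of the oxatitanacycle of the activated ester by expulsion of aryloxide instead of cycloreversion;
   - incomplete reaction at the hindered ketone;
   - decay of the acid-sensitive product during long heating.

   The fallback treats the two carbonyl groups separately and by different elements. It sets out from 9 and comes back at 13, now isolated, and through it at 14. Acid 9, as its carboxylate and alkoxide, undergoes Wittig methylenation at the ketone alone with excess Ph3P=CH2 (Ph3PCH3Br, KOt-Bu, toluene, heat). The product is 3-[(1S,4R)-4-(2-hydroxypropan-2-yl)-1-methyl-2-methylidenecyclohexyl]propanoic acid F4. Steglich esterification with 10 gives its 2-bromo-4-chlorophenyl ester F5, and silylation as in step 6 gives 13. The ester carbonyl of 13 is then methylenated with Cp2Ti(μ-CH2)(μ-Cl)AlMe2 and pyridine in THF at −40 → 0 °C. This reagent has direct precedent on phenyl esters and avoids heating.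

3. Step 9 (C5 hydrogenation). Facial selectivity may erode because the axial aryloxy group at C3 crowds the α face, and hydrogen-atom transfer to the hindered trisubstituted alkene may be slow.

   The fallback replaces stepwise radical delivery by metal-bound syn addition. It sets out from 17 and comes back at 18. Hydrogenation uses [Ir(cod)(PCy3)(py)]PF6 and H2 in CH2Cl2. The face is then chosen by approach control, since the β face is closed by the C10 methyl and the C7 side chain, and possibly by weak coordination of the α-oriented ether oxygen. This catalyst reduces hindered trisubstituted alkenes and leaves aryl halides alone. No new compound is involved.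

**Further compounds**
F1 | step 8 | 4-[(1S,4R)-1-methyl-2-methylidene-4-(2-triethylsilyloxypropan-2-yl)cyclohexyl]butan-2-one | CC(=O)CC[C@]1(C)CC[C@@H](C(C)(C)O[Si](CC)(CC)CC)CC1=C
F2 | step 8 | 3α-hydroxy-3β,10β-dimethyl-7β-(2-triethylsilyloxypropan-2-yl)-Δ5(6)-octalin | O[C@]1(C)CC[C@]2(C)CC[C@@H](C(C)(C)O[Si](CC)(CC)CC)C=C2C1
F3 | step 8 | (2-bromo-4-chlorophenyl)(2,4,6-trimethoxyphenyl)iodonium tosylate | COc1cc(OC)c([I+]c2ccc(Cl)cc2Br)c(OC)c1.Cc1ccc(cc1)S(=O)(=O)[O-]
F4 | step 7 | 3-[(1S,4R)-4-(2-hydroxypropan-2-yl)-1-methyl-2-methylidenecyclohexyl]propanoic acid | OC(=O)CC[C@]1(C)CC[C@@H](C(C)(C)O)CC1=C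
F5 | step 7 | 2-bromo-4-chlorophenyl 3-[(1S,4R)-4-(2-hydroxypropan-2-yl)-1-methyl-2-methylidenecyclohexyl]propanoate | O=C(CC[C@]1(C)CC[C@@H](C(C)(C)O)CC1=C)Oc1ccc(Cl)cc1Br
F0 | step 9 | none | none
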